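**Plan**
- Numbering follows the parent hydroxy acid: C1 is the lactone carbonyl carbon, C2–C33 are the ring CH2 groups, and C34 is the CH2 on the ring oxygen. The only ring is the 35-membered lactone.
- Retrosynthesis: cut C32–C33 (ring closure), then the ester bond C1(=O)–O, then C11–C12 and C21–C22 of the C32 chain. This leads back to 11-bromoundecanoic acid, 1,10-dibromodecane, 11-bromoundec-1-ene and 2-iodoethanol.
- Enabling feature: the ring oxygen lies two carbons (C34, C33) from the bond, so the C33–C34–O unit comes from 2-iodoethanol and C33 enters as a primary iodide β to the ester oxygen. The rest of the ring is bare polymethylene, so C32 can be the CH2= end of a terminal alkene, and a nickel-hydride reductive alkene–alkyl iodide coupling joins the two carbons directly at the sp3 level.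
- Forward: C22–C32 is joined to C12–C21 and then to C1–C11 by two copper-catalysed Grignard couplings; the acid is esterified with the C33–C34–O unit; the 35-membered ring arises last.
- Stereochemistry: none to set, since the target has no stereocentre and no double bond.

Key step: step 4

**Step 1**
Reactants: 1 11-bromoundec-1-ene; 2 1,10-dibromodecane
Product: 4 21-bromohenicos-1-ene, via undec-10-en-1-ylmagnesium bromide 3 (not isolated)
Conditions: 1, Mg turnings, THF, 40 °C; then added to 2 (4 equiv), Li2CuCl4 (3 mol %), THF, −10 °C to rt
Reagents that add atoms: none
Why: Copper-catalysed cross-coupling of a primary Grignard reagent with a primary alkyl bromide is a standard sp3–sp3 chain extension, and the excess of dibromide (recoverable by distillation) should hold the reaction at mono-coupling.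

**Step 2**
Reactants: 4 21-bromohenicos-1-ene; 5 11-bromoundecanoic acid
Product: 9 dotriacont-31-enoic acid, via henicos-20-en-1-ylmagnesium bromide 6 (not isolated), via chloromagnesium 11-bromoundecanoate 7 (not isolated), via chloromagnesium dotriacont-31-enoate 8 (not isolated)
Conditions: 4, Mg, THF, 45 °C; separately 5, MeMgCl (1.0 equiv), THF, −20 °C; then the Grignard solution, Li2CuCl4 (3 mol %), −20 °C to rt; aq. HCl
Reagents that add atoms: none
Why: The same copper-catalysed Grignard cross-coupling is well precedented on halomagnesium salts of ω-bromo acids, because the carboxylate is inert to the Grignard reagent at low temperature while the primary bromide couples.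

**Step 3**
Reactants: 9 dotriacont-31-enoic acid; 10 2-iodoethanol
Product: 11 2-iodoethyl dotriacont-31-enoate
Conditions: DCC, DMAP (10 mol %), CH2Cl2/THF, rt to 35 °C
Reagents that add atoms: none
Why: Steglich esterification (carbodiimide activation, DMAP acyl transfer) joins the acid and the primary alcohol under neutral conditions that should leave the primary iodide and the terminal alkene untouched.

**Step 4**
Reactants: 11 2-iodoethyl dotriacont-31-enoate
Product: 12 oxacyclopentatriacontan-2-one (34-tetratriacontanolide)
Conditions: NiBr2·diglyme (10 mol %), 4,4′-di-tert-butyl-2,2′-bipyridine (12 mol %), (EtO)2MeSiH (2.5 equiv), Na2CO3 (2 equiv), DMA/THF, 30 °C; 11 added by syringe pump over 24 h (about 1 mM)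
Reagents that add atoms: none
Why: Proposed new method: a bipyridine-ligated nickel hydride, formed from NiBr2, the silane and the base, should add to the monosubstituted alkene with nickel on the terminal carbon C32; the resulting primary alkyl complex of monovalent nickel abstracts iodine from C33 of the same chain, the 2-(acyloxy)ethyl radical is recaptured to give a dialkyl complex of trivalent nickel, and reductive elimination forms the C32–C33 bond. The closest known reaction type is the intermolecular nickel-hydride-catalysed anti-Markovnikov hydroalkylation of unactivated terminal alkenes with primary alkyl iodides, which tolerates esters; its use for the end-to-end closure of a large ring is the new element. The 35-membered lactone closes with both reacting carbons inside the ring (formally 35-endo with respect to the alkene), by way of a 36-membered nickelacycle. No stereocentre is formed. The step needs linear rather than branched coupling, which the unhindered CH2= terminus should secure (nickel settles on the primary carbon even after chain walking), and ring closure rather than oligomerisation, which slow addition and the strain-free unbranched chain should secure. It also needs C–C coupling to outrun loss of the carboxylate by β-elimination, which should be secured because C33 enters as a radical that does not fragment and never rests as an alkyl complex of divalent nickel.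

**Compound list**
1 | 11-bromoundec-1-ene | C=CCCCCCCCCCBr | starting material
2 | 1,10-dibromodecane | BrCCCCCCCCCCBr | starting material
3 | undec-10-en-1-ylmagnesium bromide | C=CCCCCCCCCC[Mg]Br | intermediate
4 | 21-bromohenicos-1-ene | C=CCCCCCCCCCCCCCCCCCCCBr | intermediate
5 | 11-bromoundecanoic acid | OC(=O)CCCCCCCCCCBr | starting material
6 | henicos-20-en-1-ylmagnesium bromide | C=CCCCCCCCCCCCCCCCCCCC[Mg]Br | intermediate
7 | chloromagnesium 11-bromoundecanoate | BrCCCCCCCCCCC(=O)O[Mg]Cl | intermediate
8 | chloromagnesium dotriacont-31-enoate | C=CCCCCCCCCCCCCCCCCCCCCCCCCCCCCCC(=O)O[Mg]Cl | intermediate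
9 | dotriacont-31-enoic acid | C=CCCCCCCCCCCCCCCCCCCCCCCCCCCCCCC(=O)O | intermediate
10 | 2-iodoethanol | OCCI | starting material
11 | 2-iodoethyl dotriacont-31-enoate | C=CCCCCCCCCCCCCCCCCCCCCCCCCCCCCCC(=O)OCCI | intermediate
12 | oxacyclopentatriacontan-2-one (34-tetratriacontanolide) | O=C1CCCCCCCCCCCCCCCCCCCCCCCCCCCCCCCCCO1 | target

**Total step count:** 4
**Longest linear sequence:** 4 steps (steps 1 to 4)

**Steps most likely to fail**

Step 4 (the proposed macrocyclisation). Several processes could defeat it:
- intermolecular coupling of the long flexible chains to oligomers;
- reduction of either terminus (hydrodeiodination, alkene hydrogenation or isomerisation) outrunning the slow ring closure;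
- loss of the carboxylate by β-elimination from an alkylnickel at C33;
- coupling at C31 instead of C32.

The fallback uses ring-closing metathesis and hydrogenation, both with close precedent for large lactones; it closes the ring one bond further along the chain. It sets out from acid 9. Steglich esterification with but-3-en-1-ol (DCC, DMAP, CH2Cl2/THF) would give but-3-en-1-yl dotriacont-31-enoate F1. Ring-closing metathesis (second-generation Grubbs catalyst, CH2Cl2, 40 °C, about 1 mM) with loss of ethene would give oxacyclopentatriacont-32-en-2-one F2 as an E/Z mixture. Hydrogenation (H2, 10% Pd/C, EtOAc/THF) would remove the double bond, and the fallback comes back to the route at the target 12.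

Step 1 (mono-coupling on a symmetrical dibromide). Coupling at both ends of 1,10-dibromodecane and homocoupling of the Grignard reagent could erode the yield, and separation of the long-chain products could be difficult. The fallback carries the second terminus of the ten-carbon unit as a protected alcohol. It sets out from 1 through its Grignard reagent 3. Commercial 10-bromodecan-1-ol would be protected (3,4-dihydro-2H-pyran, PPTS, CH2Cl2) as 2-[(10-bromodecyl)oxy]oxane F3. Copper-catalysed coupling with 3 (Li2CuCl4, THF, −10 °C to rt) would give 2-(henicos-20-en-1-yloxy)oxane F4. Methanolysis (PPTS, MeOH/THF, 50 °C) would give henicos-20-en-1-ol F5. Appel bromination (CBr4, PPh3, CH2Cl2) comes back to the route at compound 4.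

Step 2 (coupling on the magnesium carboxylate). The poorly soluble carboxylate salt could couple sluggishly, the Grignard reagent could homocouple, and the long-chain acid could be hard to separate from hydrocarbon by-products. The fallback carries the carboxyl group as a protected primary alcohol and adjusts the oxidation level afterwards. It sets out from 4 through its Grignard reagent 6. Commercial 11-bromoundecan-1-ol would be protected (3,4-dihydro-2H-pyran, PPTS, CH2Cl2) as 2-[(11-bromoundecyl)oxy]oxane F6. Copper-catalysed coupling with 6 (Li2CuCl4, THF) would give 2-(dotriacont-31-en-1-yloxy)oxane F7. Methanolysis (PPTS, MeOH/THF, 50 °C) would give dotriacont-31-en-1-ol F8. Jones oxidation (CrO3, H2SO4, acetone/CH2Cl2, 0 °C to rt), which spares the terminal alkene, comes back to the route at acid 9.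

**Further compounds**
F1 | step 4 | but-3-en-1-yl dotriacont-31-enoate | C=CCCCCCCCCCCCCCCCCCCCCCCCCCCCCCC(=O)OCCC=C
F2 | step 4 | oxacyclopentatriacont-32-en-2-one (E/Z mixture) | O=C1CCCCCCCCCCCCCCCCCCCCCCCCCCCCCC=CCCO1
F3 | step 1 | 2-[(10-bromodecyl)oxy]oxane (racemic) | BrCCCCCCCCCCOC1CCCCO1
F4 | step 1 | 2-(henicos-20-en-1-yloxy)oxane (racemic) | C=CCCCCCCCCCCCCCCCCCCCOC1CCCCO1
F5 | step 1 | henicos-20-en-1-ol | C=CCCCCCCCCCCCCCCCCCCCO
F6 | step 2 | 2-[(11-bromoundecyl)oxy]oxane (racemic) | BrCCCCCCCCCCCOC1CCCCO1
F7 | step 2 | 2-(dotriacont-31-en-1-yloxy)oxane (racemic) | C=CCCCCCCCCCCCCCCCCCCCCCCCCCCCCCCOC1CCCCO1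
F8 | step 2 | dotriacont-31-en-1-ol | C=CCCCCCCCCCCCCCCCCCCCCCCCCCCCCCCO
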